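Remark on the chemistry: lignan numbering is used throughout (C7/C7' benzylic, C8/C8' ring-fusion carbons, C9/C9' OCH2 carbons), and ArSi stands for 3-methoxy-4-[(triisopropylsilyl)oxy]phenyl.

## Analysis of the target

The target (17) is the mono-O-prenyl ether of (7R,7'R,8S,8'S)-pinoresinol, a furofuran lignan built on a cis-fused 3,7-dioxabicyclo[3.3.0]octane. Ring 1 is C7–O–C9'–C8'–C8 and ring 2 is C7'–O–C9–C8–C8'; Ar1 (4-hydroxy-3-methoxyphenyl) sits on C7 and Ar2 (3-methoxy-4-prenyloxyphenyl) on C7'. The four stereocentres are contiguous: C8 and C8' (both S) carry cis hydrogens at the ring fusion, and C7 and C7' (both R) hold their aryl groups on the convex face, each trans to the CH2 group on the neighbouring fusion carbon. The core is therefore C2-symmetric, and only the phenol substituents (OH against O-prenyl) break the symmetry. The sensitive sites are the two benzylic C–O bonds para to an oxygenated ring (they ionise in acid, which allows epimerisation at C7/C7' or rearrangement), the free phenol, and the prenyl aryl ether, which is acid-labile and whose alkene would not survive boranes. The difficulty is twofold: C8 and C8' carry only H, C and CH2O substituents, so their absolute configuration has to be induced by a neighbouring centre, and two chemically identical phenols must end up different. The plan rests on the fact that C8 and C8' each bear exactly one hydrogen and one CH2–O group, so each is the formal anti-Markovnikov hydration product of a 1,1-disubstituted alkene (C8=C9 and C8'=C9'), the two alkenes together forming a 2,3-disubstituted buta-1,3-diene flanked by the carbinols C7 and C7'. Those carbinols steer the hydration and are then ionised when rings 1 and 2 close through C7–O and C7'–O, so their own configuration is only a relay.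

## Retrosynthetic reasoning

**17 to 15 and 16.** The aryl O–CH2 bond of the prenyl ether is cut last. The prenyl alkene would be hydroborated by 10 and the ether would not tolerate the acid of the ring closure, so it cannot be carried earlier. What is gained is the C2-symmetric bisphenol 15, so every earlier operation acts on both halves at once. The forward step must alkylate one of two equivalent phenols; because of the symmetry either phenol gives the same mono-ether, but the step is statistical.

**15 to 14.** The two phenol O–H bonds are traced back to O–Si bonds. The triisopropylsilyl ether is chosen because it survives organometallic, tin, copper, borane and acid steps and keeps the para oxygen electron-releasing. The forward step is a fluoride desilylation that must leave the benzylic ethers alone.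

**14 to 13.** Both benzylic C–O bonds are cut, C7–O (to C9') in ring 1 and C7'–O (to C9) in ring 2. These bonds form easily because a benzylic carbon para to oxygen ionises under mild acid. Cutting the C9–O bonds instead would need activation of the primary alcohols and would carry the C7 configuration over with retention. The gain is the acyclic tetraol 13, in which only C8 and C8' must have the final configuration. The forward step must close both rings 5-exo under kinetic control so that each aryl group ends up on the convex face.

**13 to 9 (with 10 and 11).** The C9–O and C9'–O bonds and the C8–H and C8'–H bonds are cut, which is a double hydroboration–oxidation. This is the only point at which C8 and C8' can be addressed through a neighbouring group: each alkene is 1,1-disubstituted and allylic to a carbinol. The gain is a diene with no stereocentre at C8 or C8' and two identical relay centres. The forward step must put boron on the terminal carbons only and add anti to each carbinol oxygen at both alkenes.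

**9 to 8.** The central sp2–sp2 bond C8–C8' is cut symmetrically. This makes the skeleton from two identical halves, each with one stereocentre, and joining two enantioenriched halves diverts the minor enantiomer into a separable meso compound. The forward homocoupling must leave the free, ionisable carbinols untouched.

**8 to 6 and 7.** The C8–Sn and C9–H bonds are cut, a hydrostannation of a terminal alkyne with 7. An alkyne is chosen as the precursor because it comes from a single cheap reagent and is small enough for the resolution below. The forward step must deliver tin to the internal carbon.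

**6 to 5.** The single enantiomer is traced back to the racemate. A ketone reduction at C7 was set aside: both groups flanking such a carbonyl would be flat and unsaturated (aryl against an alkynyl or 2-substituted alkenyl group), so neither the sense nor the level of induction of a reduction catalyst could be predicted. A lipase, by contrast, separates an aryl from an ethynyl group with a well-established preference. The forward step is a kinetic resolution by acylation that leaves 6 unreacted.

**5 to 3 and 4, and 3 to 1 and 2.** The C7–C8 bond is cut to the aldehyde 3 and the acetylide 4, and the O–Si bond of 3 to vanillin 1 and the silyl chloride 2. Both forward steps are standard.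

## Alternatives that were turned down

**Alternative 1:** donor–acceptor cyclopropane opened into ring 2.
- Disconnection: the C7'–O bond of ring 2 together with the C7'–C8 bond of a cyclopropane fused to a γ-lactone that stands in for ring 1 (C7 as carbonyl, Ar1 absent).
- Forward key step: Sc(OTf)3 would ionise cyclopropane lactone A1 between the aryl-bearing carbon C7' and the lactone α-carbon C8. The C9 hydroxyl on C8 traps the benzylic cation 5-exo, and protonation of the lactone enolate sets the cis ring fusion, giving bicyclic lactone A2.
- For it: the Lewis acid is catalytic, the ring fusion is enforced by the bicycle, and the aryl group goes to the convex face. It is stronger than the chosen plan on one point: Ar2 and Ar1 enter at different stages, so the two phenols are distinguished by construction and no statistical etherification is needed.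
- Against it: A2 holds only half of the skeleton. An Ar1 nucleophile must still add to the lactone carbonyl C7 and the resulting C7–OH must be removed. Hydride delivery to that oxocarbenium ion from the open convex face would place Ar1 endo, the C7 epimer of the target, and acid equilibration meets an exo/endo pair of similar stability. A1 itself needs an enantioselective cyclopropanation and a quaternary C8 bearing the hydroxymethyl group.
- Comparison: it is longer and leaves C7 unsolved. The chosen plan sets C7 and C7' together in one exo-selective closure and uses every step twice, at the price of a statistical last step.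

**Alternative 2:** titanocene epoxide-opening radical cascade.
- Disconnection: C8–C8' (ring 1) and C7'–O (ring 2) in one radical–polar cascade from epoxy ether A3, in which C7 already carries Ar1 and the ether oxygen, C8–C9 is a terminal epoxide and C8'=C7' is the (E)-alkene of an Ar2 cinnamyl group.
- Forward key step: Cp2TiCl (trivalent titanium) opens the epoxide homolytically to a secondary C8 radical with a titanium alkoxide on C9. 5-exo-trig addition to the alkene forms C8–C8' and a benzylic C7' radical; after oxidation of that centre with iodine the C9 alkoxide closes ring 2 to give A4.
- For it: both rings and three stereocentres come from one flask, the route is convergent and short, and the two silyl groups of A4 differ, so the phenol to be prenylated can be released selectively. On differentiation and step count it is stronger than the chosen plan.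
- Against it: all selectivity hangs on the single centre C7 acting through an early radical transition state. The cascade needs C7/C8 trans and C8/C8' cis at once; only the cis isomer can close ring 2, so the trans fraction is lost. Capture at C7' adds a further stereochemical question, two equivalents of the titanium reagent are consumed, and A3 must itself be made enantiopure by an asymmetric epoxidation or a resolution.
- Comparison: the chosen plan sets C8 and C8' by closed-shell additions next to a stereocentre of known directing sense, and C7/C7' by a closure that follows the kinetic preference of quinone-methide ring closures.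

**Alternative 3:** three-component conjugate addition–aldol on a chiral butenolide.
- Disconnection: C7–C8 and C7'–C8'; both aryl-bearing carbons are attached in one operation to a four-carbon butenolide that supplies C8, C8', C9 and C9'.
- Forward key step: the 2-lithio derivative of dithiane A5 (an Ar1 acyl anion equivalent) adds 1,4 to butenolide A6 anti to its menthyloxy group, and the lactone enolate is trapped by aldehyde A7 trans to the new substituent, giving A8.
- For it: it is highly convergent, the auxiliary controls the absolute configuration at C8 and C8' with a dependable trans relationship, and the prenyl ether is already in place on Ar2, so there is no statistical step. On that point it is stronger than the chosen plan.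
- Against it: A8 is far from the target in oxidation state. C7 is a dithioketal, C9' a lactone carbonyl and C9 an acetal carbon carrying the auxiliary. The dithiane must be removed with thiophilic or oxidising reagents in the presence of the prenyl alkene and two electron-rich rings, C7 must be reduced, and the lactone acetal must be opened reductively to the alcohol level. The final acid-mediated double ring closure then has to be survived by the acid-labile prenyl ether. The auxiliary is stoichiometric and five or six further steps are needed.
- Comparison: both routes converge on the oxidation pattern of 13, but the chosen plan reaches 13 in six steps without redox adjustment and prenylates only after the acid step.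

Key step: step 6

## Route

Step 1
Reactants: 1 vanillin (4-hydroxy-3-methoxybenzaldehyde); 2 triisopropylsilyl chloride
Product: 3 3-methoxy-4-[(triisopropylsilyl)oxy]benzaldehyde
Conditions: imidazole, DMF, 0 °C → rt
Reagents that add atoms: triisopropylsilyl chloride 2, CC(C)[Si](Cl)(C(C)C)C(C)C
Why: Silyl ether formation at the phenol through the N-silylimidazolium species; the bulky silyl ether withstands the Grignard, tin, copper, borane and acid steps that follow and keeps the para oxygen electron-releasing for the later benzylic ionisation.

Step 2
Reactants: 3 3-methoxy-4-[(triisopropylsilyl)oxy]benzaldehyde; 4 ethynylmagnesium bromide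
Product: 5 rac-1-{3-methoxy-4-[(triisopropylsilyl)oxy]phenyl}prop-2-yn-1-ol
Conditions: HC≡CMgBr, THF, 0 °C; aq. NH4Cl
Reagents that add atoms: ethynylmagnesium bromide 4, C#C[Mg]Br
Why: Grignard addition of the acetylide to the aldehyde forms the C7–C8 bond; the two alkyne carbons become C8 and C9 of each half, and the aryl silyl ether is inert to the reagent.

Step 3
Reactants: 5 rac-1-{3-methoxy-4-[(triisopropylsilyl)oxy]phenyl}prop-2-yn-1-ol
Product: 6 (S)-1-{3-methoxy-4-[(triisopropylsilyl)oxy]phenyl}prop-2-yn-1-ol
Conditions: immobilised Candida antarctica lipase B (Novozym 435), vinyl acetate, MTBE, 30 °C, stopped just past half conversion; chromatographic separation from the acetate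
Reagents that add atoms: none
Why: Lipase-catalysed kinetic resolution by irreversible transesterification: the enzyme acylates the enantiomer that fits the slim ethynyl group into its medium pocket and the aryl group into the large one, which is the (R)-alcohol, so the (S)-alcohol 6 stays unacylated and going slightly beyond half conversion secures its enantiopurity. This sets the relay centre C7 (and C7'); at most half of 5 is used, and the (R)-acetate can be returned to 5 by methanolysis, oxidation and reduction.

Step 4
Reactants: 6 (S)-1-{3-methoxy-4-[(triisopropylsilyl)oxy]phenyl}prop-2-yn-1-ol; 7 tributyltin hydride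
Product: 8 (R)-1-{3-methoxy-4-[(triisopropylsilyl)oxy]phenyl}-2-(tributylstannyl)prop-2-en-1-ol
Conditions: Bu3SnH, Mo(CO)3(CNtBu)3 (cat.), hydroquinone (cat.), THF, 55 °C
Reagents that add atoms: tributyltin hydride 7, CCCC[SnH](CCCC)CCCC
Why: Molybdenum-catalysed syn-hydrostannation of a terminal alkyne; with this isonitrile complex and a propargylic oxygen substituent tin goes to the internal carbon, and the radical inhibitor suppresses the free-radical addition that would put tin on the terminal carbon. The carbinol centre is not involved; its descriptor changes from S to R only because the tin-bearing carbon now outranks the aryl group.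

Step 5
Reactants: 8 (R)-1-{3-methoxy-4-[(triisopropylsilyl)oxy]phenyl}-2-(tributylstannyl)prop-2-en-1-ol (two molecules)
Product: 9 (1R,4R)-1,4-bis{3-methoxy-4-[(triisopropylsilyl)oxy]phenyl}-2,3-dimethylidenebutane-1,4-diol
Conditions: CuCl2, DMF, 0 °C → rt, argon
Reagents that add atoms: none
Why: Copper-mediated oxidative homocoupling of an alkenylstannane: tin-to-copper transmetalation gives an alkenylcopper species that dimerises on oxidation by the divalent copper salt and forms the C8–C8' bond. The carbinol centres are untouched, and residual (S)-monomer ends up mainly in the separable meso diastereomer, which raises the enantiopurity of C2-symmetric 9.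

Step 6
Reactants: 9 (1R,4R)-1,4-bis{3-methoxy-4-[(triisopropylsilyl)oxy]phenyl}-2,3-dimethylidenebutane-1,4-diol; 10 9-borabicyclo[3.3.1]nonane (9-BBN); 11 sodium perborate tetrahydrate
Product: 13 (1S,2S,3S,4S)-1,4-bis{3-methoxy-4-[(triisopropylsilyl)oxy]phenyl}-2,3-bis(hydroxymethyl)butane-1,4-diol, via tetra(9-BBN) borinate–alkylborane adduct 12 (not isolated)
Conditions: 9-BBN (excess), THF, 0 °C → rt; then NaBO3·4H2O, THF/H2O, rt
Reagents that add atoms: sodium perborate tetrahydrate 11, O.O.O.O.[Na+].[O-]OB=O (oxygen on C9 and C9'); 9-borabicyclo[3.3.1]nonane 10, B1C2CCCC1CCC2 (boron and carbon stay only in 12; 13 keeps only hydrogen on C8 and C8')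
Why: The two carbinols first give O-borinates with loss of H2, after which each twisted, electronically isolated 1,1-disubstituted alkene undergoes concerted four-centre syn addition of B–H, boron going to the terminal carbon (C9, then C9') and hydrogen to C8 or C8'. The closest known reaction type is the anti-selective hydroboration of 1,1-disubstituted allylic alcohols and ethers with 9-BBN, and no ring is closed in this step. C8 is controlled by C7: in the reactive rotamer the carbinol C–H lies near the alkene plane on the CH2 side, the aryl group stands perpendicular and shields one face, and the bulky borane enters opposite to the aryl group with the O-borinate on the outside, which gives the anti relation between the C7 oxygen and the C8–C8' bond, that is (7S,8S). C8' is set in the same way by C7' in the second hydroboration; the C8 centre formed first is also allylic to that alkene and, with its hydrogen eclipsing the alkene, turns its branched C7 arm away from the same face, so both inductions should point the same way and give the C2-symmetric (8S,8'S) pair. Perborate oxidation replaces each C–B bond by C–O with retention, cleaves the borinates and is mild enough to spare the aryl silyl ethers. The step needs complete terminal regioselectivity, which a dialkylborane on a 1,1-disubstituted alkene secures, and high facial selectivity at both alkenes, which rests on the aryl-against-hydrogen size difference at each carbinol.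

Step 7
Reactants: 13 (1S,2S,3S,4S)-1,4-bis{3-methoxy-4-[(triisopropylsilyl)oxy]phenyl}-2,3-bis(hydroxymethyl)butane-1,4-diol
Product: 14 (7R,7'R,8S,8'S)-pinoresinol bis(triisopropylsilyl) ether, i.e. (1S,2R,5S,6R)-2,6-bis{3-methoxy-4-[(triisopropylsilyl)oxy]phenyl}-3,7-dioxabicyclo[3.3.0]octane
Conditions: CSA (cat.), 4 Å molecular sieves, CH2Cl2, 0 °C → rt; Et3N quench as soon as 13 is consumed
Reagents that add atoms: none
Why: Acid-catalysed ionisation of each benzylic alcohol gives a p-silyloxybenzyl cation (a silylated quinone methide) that is captured 5-exo by the primary hydroxyl of the other half (C9'–OH onto C7, C9–OH onto C7'). C7 and C7' are set here under kinetic control on planar cations, so the relay configuration of 13 no longer matters: the first closure puts the aryl group trans to the C8 substituent and the second, onto a cis-fused bicycle, puts its aryl group on the convex face. C8 and C8' are not touched.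

Step 8
Reactants: 14 (7R,7'R,8S,8'S)-pinoresinol bis(triisopropylsilyl) ether
Product: 15 (7R,7'R,8S,8'S)-pinoresinol
Conditions: Bu4NF, THF, 0 °C; aq. NH4Cl
Reagents that add atoms: none
Why: Fluoride cleavage of the aryl silyl ethers, driven by the Si–F bond and the phenoxide leaving group; the benzylic ethers and all four stereocentres are inert to these mildly basic conditions.

Step 9
Reactants: 15 (7R,7'R,8S,8'S)-pinoresinol; 16 prenyl bromide (1-bromo-3-methylbut-2-ene)
Product: 17 (7R,7'R,8S,8'S)-pinoresinol mono-O-prenyl ether, i.e. 4-[(1R,3aS,4R,6aS)-4-{3-methoxy-4-[(3-methylbut-2-en-1-yl)oxy]phenyl}tetrahydro-1H,3H-furo[3,4-c]furan-1-yl]-2-methoxyphenol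
Conditions: prenyl bromide (1 equiv), K2CO3, DMF, 0 °C → rt
Reagents that add atoms: prenyl bromide 16, CC(C)=CCBr
Why: Williamson ether synthesis on one of two equivalent phenols; because 15 is C2-symmetric either phenol gives the same mono-ether 17, and the limiting amount of 16 holds back bis-alkylation while unreacted 15 is recovered and recycled. Direct SN2 at the primary allylic bromide gives the linear prenyl ether.

## Compound list

1 | vanillin (4-hydroxy-3-methoxybenzaldehyde) | COc1cc(C=O)ccc1O | starting material
2 | triisopropylsilyl chloride | CC(C)[Si](Cl)(C(C)C)C(C)C | starting material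
3 | 3-methoxy-4-[(triisopropylsilyl)oxy]benzaldehyde | COc1cc(C=O)ccc1O[Si](C(C)C)(C(C)C)C(C)C | intermediate
4 | ethynylmagnesium bromide | C#C[Mg]Br | starting material
5 | rac-1-{3-methoxy-4-[(triisopropylsilyl)oxy]phenyl}prop-2-yn-1-ol | COc1cc(C(O)C#C)ccc1O[Si](C(C)C)(C(C)C)C(C)C | intermediate
6 | (S)-1-{3-methoxy-4-[(triisopropylsilyl)oxy]phenyl}prop-2-yn-1-ol | COc1cc([C@@H](O)C#C)ccc1O[Si](C(C)C)(C(C)C)C(C)C | intermediate
7 | tributyltin hydride | CCCC[SnH](CCCC)CCCC | starting material
8 | (R)-1-{3-methoxy-4-[(triisopropylsilyl)oxy]phenyl}-2-(tributylstannyl)prop-2-en-1-ol | COc1cc([C@@H](O)C(=C)[Sn](CCCC)(CCCC)CCCC)ccc1O[Si](C(C)C)(C(C)C)C(C)C | intermediate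
9 | (1R,4R)-1,4-bis{3-methoxy-4-[(triisopropylsilyl)oxy]phenyl}-2,3-dimethylidenebutane-1,4-diol | COc1cc([C@@H](O)C(=C)C(=C)[C@H](O)c2ccc(O[Si](C(C)C)(C(C)C)C(C)C)c(OC)c2)ccc1O[Si](C(C)C)(C(C)C)C(C)C | intermediate
10 | 9-borabicyclo[3.3.1]nonane (9-BBN) | B1C2CCCC1CCC2 | starting material
11 | sodium perborate tetrahydrate | O.O.O.O.[Na+].[O-]OB=O | starting material
12 | tetra(9-BBN) adduct: (1S,2R,3R,4S)-1,4-bis(9-borabicyclo[3.3.1]non-9-yloxy)-2,3-bis(9-borabicyclo[3.3.1]non-9-ylmethyl)-1,4-bis{3-methoxy-4-[(triisopropylsilyl)oxy]phenyl}butane | COc1cc([C@@H](OB2C3CCCC2CCC3)[C@H](CB2C3CCCC2CCC3)[C@@H](CB2C3CCCC2CCC3)[C@H](OB2C3CCCC2CCC3)c2ccc(O[Si](C(C)C)(C(C)C)C(C)C)c(OC)c2)ccc1O[Si](C(C)C)(C(C)C)C(C)C | intermediate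
13 | (1S,2S,3S,4S)-1,4-bis{3-methoxy-4-[(triisopropylsilyl)oxy]phenyl}-2,3-bis(hydroxymethyl)butane-1,4-diol | COc1cc([C@@H](O)[C@H](CO)[C@@H](CO)[C@H](O)c2ccc(O[Si](C(C)C)(C(C)C)C(C)C)c(OC)c2)ccc1O[Si](C(C)C)(C(C)C)C(C)C | intermediate
14 | (7R,7'R,8S,8'S)-pinoresinol bis(triisopropylsilyl) ether | COc1cc([C@@H]2OC[C@@H]3[C@H]2CO[C@H]3c2ccc(O[Si](C(C)C)(C(C)C)C(C)C)c(OC)c2)ccc1O[Si](C(C)C)(C(C)C)C(C)C | intermediate
15 | (7R,7'R,8S,8'S)-pinoresinol | COc1cc([C@@H]2OC[C@@H]3[C@H]2CO[C@H]3c2ccc(O)c(OC)c2)ccc1O | intermediate
16 | prenyl bromide (1-bromo-3-methylbut-2-ene) | CC(C)=CCBr | starting material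
17 | (7R,7'R,8S,8'S)-pinoresinol mono-O-prenyl ether (CNP0185952.2) | COc1cc([C@@H]2OC[C@@H]3[C@H]2CO[C@H]3c2ccc(OCC=C(C)C)c(OC)c2)ccc1O | target

## Step count and least certain steps

Total step count: 9. Longest linear sequence: 9 steps (1 to 17).

**Step 6 (key step).** The most likely failure is insufficient facial selectivity. The first hydroboration takes place on a substrate whose carbinols are masked only as borinates formed in the flask, and the second alkene is flanked by two allylic stereocentres (C7' and the new C8), whose inductions are expected, but not known, to reinforce each other. Either effect would give diastereomeric tetraols that are hard to separate. The fallback sets out from 9 and returns at 14. Both carbinols are silylated (TBSCl, imidazole, DMF) to the bis(tert-butyldimethylsilyl) ether F1. This is the ether class for which the anti-selective 9-BBN hydroboration is best documented, and its fixed, very bulky silyloxy/aryl centres give the carbinol control more weight. Hydroboration with 10 and oxidation with 11 should give the 1,4-diol F2. F2 is not deprotected: BF3·OEt2 in CH2Cl2 at low temperature ionises the electron-rich benzylic silyl ethers directly, and capture by the two primary hydroxyls closes both rings to give 14.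

**Step 4.** Incomplete regiocontrol is the risk: the bulky aryl carbinol may divert some tin to the terminal carbon, and the isomeric stannanes are difficult to separate. The fallback sets out from 6 and returns at 9, replacing tin by boron and the copper-mediated coupling by a palladium-catalysed one. Copper-catalysed protoboration with (SIMes)CuCl (monovalent copper), NaOtBu, B2pin2 and MeOH in THF puts boron on the internal carbon of terminal alkynes that carry a propargylic oxygen and should give the alkenylboronate F3. Oxidative homocoupling of F3 with Pd(OAc)2 (divalent palladium, catalytic), aqueous K2CO3 and O2 as terminal oxidant then forms the C8–C8' bond of 9.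

**Step 5.** Protodestannylation, or ionisation of the allylic, benzylic carbinol by the Lewis-acidic copper salt, may compete with transmetalation and lower the yield of the dimer. The fallback sets out from 8 and returns at 9 and swaps the oxidative coupling for a reductive one. Tin–iodine exchange with I2 in CH2Cl2 at 0 °C gives the alkenyl iodide F4 with the carbinol untouched. Ni(cod)2 (zerovalent nickel, stoichiometric) with PPh3 in DMF then couples two molecules by oxidative addition, metathesis to a dialkenylnickel species and reductive elimination.

**Step 7.** The product ethers can re-ionise under the acid that forms them, so stereochemical drift toward the C7 epimer (one aryl endo, of similar stability) is the main risk. Closure of a benzylic hydroxyl onto the other benzylic cation (a 2,5-diaryltetrahydrofuran) and Friedel–Crafts attack by the second ring are further competing processes. The fallback sets out from 13 and returns at 15. Desilylation with Bu4NF first gives the free bisphenol tetraol F5. On gentle warming in a weakly acidic aqueous buffer each p-hydroxybenzyl alcohol loses water to a neutral p-quinone methide, which is trapped by the primary hydroxyl in the same 5-exo sense, as in the ring closure that follows oxidative phenol coupling. Under these non-ionising conditions the closed rings do not reopen.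

**Step 9.** Over-alkylation is unavoidable in a statistical mono-etherification of two equivalent phenols, so the yield per pass is limited and three components must be separated. The fallback sets out from 14 and returns at 17 and moves the statistical event to a step whose other products go straight back into the route. One equivalent of Bu4NF at low temperature removes a single silyl group to give the mono-silyl ether F6; recovered 14 is reused and any 15 is resilylated with 2. The one free phenol of F6 is alkylated to completion with excess 16 and K2CO3 to give F7, which cannot be over-alkylated. Bu4NF then cleaves the remaining silyl ether to give 17.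

## Further compounds

F1 | step 6 | (1R,4R)-1,4-bis(tert-butyldimethylsilyloxy)-1,4-bis{3-methoxy-4-[(triisopropylsilyl)oxy]phenyl}-2,3-dimethylidenebutane | COc1cc([C@@H](O[Si](C)(C)C(C)(C)C)C(=C)C(=C)[C@H](O[Si](C)(C)C(C)(C)C)c2ccc(O[Si](C(C)C)(C(C)C)C(C)C)c(OC)c2)ccc1O[Si](C(C)C)(C(C)C)C(C)C
F2 | step 6 | (2S,3S)-2,3-bis[(S)-(tert-butyldimethylsilyloxy){3-methoxy-4-[(triisopropylsilyl)oxy]phenyl}methyl]butane-1,4-diol | COc1cc([C@@H](O[Si](C)(C)C(C)(C)C)[C@H](CO)[C@@H](CO)[C@H](O[Si](C)(C)C(C)(C)C)c2ccc(O[Si](C(C)C)(C(C)C)C(C)C)c(OC)c2)ccc1O[Si](C(C)C)(C(C)C)C(C)C
F3 | step 4 | (S)-1-{3-methoxy-4-[(triisopropylsilyl)oxy]phenyl}-2-(4,4,5,5-tetramethyl-1,3,2-dioxaborolan-2-yl)prop-2-en-1-ol | COc1cc([C@@H](O)C(=C)B2OC(C)(C)C(C)(C)O2)ccc1O[Si](C(C)C)(C(C)C)C(C)C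
F4 | step 5 | (R)-2-iodo-1-{3-methoxy-4-[(triisopropylsilyl)oxy]phenyl}prop-2-en-1-ol | COc1cc([C@@H](O)C(I)=C)ccc1O[Si](C(C)C)(C(C)C)C(C)C
F5 | step 7 | (1S,2S,3S,4S)-1,4-bis(4-hydroxy-3-methoxyphenyl)-2,3-bis(hydroxymethyl)butane-1,4-diol | COc1cc([C@@H](O)[C@H](CO)[C@@H](CO)[C@H](O)c2ccc(O)c(OC)c2)ccc1O
F6 | step 9 | (7R,7'R,8S,8'S)-pinoresinol mono(triisopropylsilyl) ether | COc1cc([C@@H]2OC[C@@H]3[C@H]2CO[C@H]3c2ccc(O[Si](C(C)C)(C(C)C)C(C)C)c(OC)c2)ccc1O
F7 | step 9 | (7R,7'R,8S,8'S)-pinoresinol O-prenyl O'-triisopropylsilyl ether | COc1cc([C@@H]2OC[C@@H]3[C@H]2CO[C@H]3c2ccc(OCC=C(C)C)c(OC)c2)ccc1O[Si](C(C)C)(C(C)C)C(C)C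
A1 | alternative 1 | 6-exo-[4-(tert-butyldimethylsilyloxy)-3-methoxyphenyl]-1-(hydroxymethyl)-3-oxabicyclo[3.1.0]hexan-2-one | O=C1OC[C@H]2[C@H](c3ccc(O[Si](C)(C)C(C)(C)C)c(OC)c3)[C@@]12CO
A2 | alternative 1 | 6-exo-[4-(tert-butyldimethylsilyloxy)-3-methoxyphenyl]-3,7-dioxabicyclo[3.3.0]octan-2-one (cis-fused, C8, C8' and C7' as in the target) | O=C1OC[C@@H]2[C@H]1CO[C@H]2c1ccc(O[Si](C)(C)C(C)(C)C)c(OC)c1
A3 | alternative 2 | (E)-3-[4-(tert-butyldimethylsilyloxy)-3-methoxyphenyl]allyl ether of {3-methoxy-4-[(triisopropylsilyl)oxy]phenyl}(oxiran-2-yl)methanol (C7 as in the target; epoxide carbon drawn in one configuration, lost in the radical step) | COc1cc([C@H](OC/C=C/c2ccc(O[Si](C)(C)C(C)(C)C)c(OC)c2)[C@H]2CO2)ccc1O[Si](C(C)C)(C(C)C)C(C)C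
A4 | alternative 2 | (7R,7'R,8S,8'S)-pinoresinol O-triisopropylsilyl O'-tert-butyldimethylsilyl ether | COc1cc([C@@H]2OC[C@@H]3[C@H]2CO[C@H]3c2ccc(O[Si](C)(C)C(C)(C)C)c(OC)c2)ccc1O[Si](C(C)C)(C(C)C)C(C)C
A5 | alternative 3 | 2-{3-methoxy-4-[(triisopropylsilyl)oxy]phenyl}-1,3-dithiane | COc1cc(C2SCCCS2)ccc1O[Si](C(C)C)(C(C)C)C(C)C
A6 | alternative 3 | (5S)-5-[(1S,2R,5S)-menthyloxy]furan-2(5H)-one | O=C1C=C[C@@H](O[C@H]2C[C@@H](C)CC[C@@H]2C(C)C)O1
A7 | alternative 3 | 3-methoxy-4-[(3-methylbut-2-en-1-yl)oxy]benzaldehyde (O-prenylvanillin) | COc1cc(C=O)ccc1OCC=C(C)C
A8 | alternative 3 | trans,trans-3-[hydroxy(3-methoxy-4-prenyloxyphenyl)methyl]-4-(2-{3-methoxy-4-[(triisopropylsilyl)oxy]phenyl}-1,3-dithian-2-yl)-5-menthyloxy-γ-butyrolactone | O=C1[C@@H]([C@@H](O)c2ccc(OCC=C(C)C)c(OC)c2)[C@H](C2(c3ccc(O[Si](C(C)C)(C(C)C)C(C)C)c(OC)c3)SCCCS2)[C@@H](O[C@H]2C[C@@H](C)CC[C@@H]2C(C)C)O1
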